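## Retrosynthetic overview

1. Target 22 comes from hydrogenolysis of dibenzyl ether 21. Its threo-(1R,2R) arylglycerol ether arm comes from an Evans syn-glycolate aldol of aryloxyacetyl imide 16 with O-benzylvanillin 17, followed by reductive removal of the auxiliary.
2. Imide 16 comes from O-alkylation of the silyl-masked phenol of lactone 13 (a matairesinol carrying one OBn and one OTBS) with chloroacetyl imide 14.
3. Lactone 13 comes from the key C–C bond between the two α-carbons (lactone C-3/C-4): oxidative hetero-coupling of the enolates of imide 5 and ester 7, one enolate reacting in its one-electron-oxidised (enolonium-type) form.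
4. The only ring made is the γ-butyrolactone, closed right after the coupling (imide reduction, lactonisation, epimerisation to trans). All arenes are bought.
5. Stereocontrol: C-4 by the auxiliary in the coupling, C-3 by equilibration, both arm centres by the aldol.

Assumption: compounds 1, 3, 6, 14 and 17 are purchased as catalogue compounds.

## Route

Step 1
Reactants: 1 3-(4-hydroxy-3-methoxyphenyl)propanoic acid (dihydroferulic acid)
Product: 2 3-[4-(benzyloxy)-3-methoxyphenyl]propanoic acid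
Conditions: BnBr (1.2 eq), KOH (2.5 eq), EtOH/H2O, reflux; then 2 M HCl
Reagents that add atoms: benzyl bromide, BrCc1ccccc1
Why: Williamson ether synthesis; in aqueous alcohol the phenoxide of the dianion is far more nucleophilic than the carboxylate and any benzyl ester is saponified by the excess KOH, so the ether acid is obtained directly on acidification.

Step 2
Reactants: 2 3-[4-(benzyloxy)-3-methoxyphenyl]propanoic acid; 3 (S)-4-benzyloxazolidin-2-one
Product: 5 (S)-4-benzyl-3-{3-[4-(benzyloxy)-3-methoxyphenyl]propanoyl}oxazolidin-2-one, via mixed pivalic anhydride 4 (not isolated)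
Conditions: PivCl, Et3N, THF, −20 °C; then 3, LiCl, −20 °C → rt
Reagents that add atoms: none
Why: N-acylation of the oxazolidinone through the mixed pivalic anhydride (LiCl-promoted), with attack at the unhindered acyl group.

Step 3
Reactants: 6 methyl 3-(4-hydroxy-3-methoxyphenyl)propanoate
Product: 7 methyl 3-[4-(tert-butyldimethylsilyloxy)-3-methoxyphenyl]propanoate
Conditions: TBSCl, imidazole, DMF, rt
Reagents that add atoms: tert-butyldimethylsilyl chloride, CC(C)(C)[Si](C)(C)Cl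
Why: Phenol silylation; the aryl silyl ether tolerates LDA at −78 °C and is orthogonal to the benzyl ether of 5.

Step 4
Reactants: 5 (S)-4-benzyl-3-{3-[4-(benzyloxy)-3-methoxyphenyl]propanoyl}oxazolidin-2-one; 7 methyl 3-[4-(tert-butyldimethylsilyloxy)-3-methoxyphenyl]propanoate
Product: 10 methyl (3R)-3-[4-(benzyloxy)-3-methoxybenzyl]-4-[(S)-4-benzyl-2-oxooxazolidin-3-yl]-2-[4-(tert-butyldimethylsilyloxy)-3-methoxybenzyl]-4-oxobutanoate (C-2 epimer mixture), via lithium imide enolate 8 (not isolated), via lithium ester enolate 9 (not isolated)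
Conditions: 5 (1 eq), 7 (1.5 eq), LDA (2.6 eq), THF, −78 °C, 30 min; Fe(acac)3 (2.6 eq), −78 °C → rt
Reagents that add atoms: none
Why: Oxidative enolate hetero-coupling (Baran type), in which Fe(III) oxidises the ester enolate in the mixed lithium aggregate to an electrophilic α-carbonyl radical (enolonium equivalent) that the imide enolate captures, joining two nucleophilic α-carbons; the chelated (Z)-imide enolate reacts on the face opposite the auxiliary benzyl group, as in Evans alkylation, setting the imide α-carbon (future C-4) as R, while the ester α-carbon (future C-3) forms as a mixture that step 5 corrects.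

Step 5
Reactants: 10 methyl (3R)-3-[4-(benzyloxy)-3-methoxybenzyl]-4-[(S)-4-benzyl-2-oxooxazolidin-3-yl]-2-[4-(tert-butyldimethylsilyloxy)-3-methoxybenzyl]-4-oxobutanoate (C-2 epimer mixture)
Product: 13 (3R,4R)-4-[4-(benzyloxy)-3-methoxybenzyl]-3-[4-(tert-butyldimethylsilyloxy)-3-methoxybenzyl]dihydrofuran-2(3H)-one, via hydroxy ester 11 (not isolated), via 3-epimeric lactone 12 (not isolated)
Conditions: NaBH4 (4 eq), THF/H2O 4:1, 0 °C → rt; then DBU (0.5 eq), PhMe, 60 °C
Reagents that add atoms: none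
Why: Chemoselective borohydride reduction of the N-acyloxazolidinone (more electrophilic than the methyl ester) frees the primary alcohol, which lactonises 5-exo onto the ester, and DBU then epimerises C-3 through the lactone enolate to the thermodynamically preferred trans (3R) isomer while the non-enolisable C-4 (R) is untouched.

Step 6
Reactants: 13 (3R,4R)-4-[4-(benzyloxy)-3-methoxybenzyl]-3-[4-(tert-butyldimethylsilyloxy)-3-methoxybenzyl]dihydrofuran-2(3H)-one; 14 (S)-4-benzyl-3-(2-chloroacetyl)oxazolidin-2-one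
Product: 16 (3R,4R)-4-[4-(benzyloxy)-3-methoxybenzyl]-3-(4-{2-[(S)-4-benzyl-2-oxooxazolidin-3-yl]-2-oxoethoxy}-3-methoxybenzyl)dihydrofuran-2(3H)-one, via caesium phenoxide 15 (not isolated)
Conditions: CsF (1.5 eq), NaI (0.1 eq), DMF, 0 °C → rt
Reagents that add atoms: none
Why: One-pot fluoride desilylation and Williamson O-alkylation; the naked caesium phenoxide displaces chloride from the activated α-chloro imide by SN2 (any phenol already freed in step 5 reacts the same way) and no stereocentre is touched.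

Step 7
Reactants: 16 (3R,4R)-4-[4-(benzyloxy)-3-methoxybenzyl]-3-(4-{2-[(S)-4-benzyl-2-oxooxazolidin-3-yl]-2-oxoethoxy}-3-methoxybenzyl)dihydrofuran-2(3H)-one; 17 4-(benzyloxy)-3-methoxybenzaldehyde
Product: 20 (3R,4R)-4-[4-(benzyloxy)-3-methoxybenzyl]-3-[4-({(1R,2S)-1-[4-(benzyloxy)-3-methoxyphenyl]-3-[(S)-4-benzyl-2-oxooxazolidin-3-yl]-1-hydroxy-3-oxopropan-2-yl}oxy)-3-methoxybenzyl]dihydrofuran-2(3H)-one, via boron enolate 18 (not isolated), via boron aldolate 19 (not isolated)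
Conditions: Bu2BOTf (1.2 eq), iPr2NEt (1.4 eq), CH2Cl2, −78 → 0 °C; 17 (1.3 eq), −78 → 0 °C; pH 7 buffer, MeOH, 30% H2O2, 0 °C
Reagents that add atoms: none
Why: Evans syn-aldol of a glycolate-type imide; soft enolisation gives only the (Z)-boron enolate of the imide (the lactone is not enolised) and the Zimmerman–Traxler transition state under control of the (S)-auxiliary gives the syn (2S,3R) adduct, which is the threo arrangement that becomes (1R,2R) in the arm after reduction.

Step 8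
Reactants: 20 (3R,4R)-4-[4-(benzyloxy)-3-methoxybenzyl]-3-[4-({(1R,2S)-1-[4-(benzyloxy)-3-methoxyphenyl]-3-[(S)-4-benzyl-2-oxooxazolidin-3-yl]-1-hydroxy-3-oxopropan-2-yl}oxy)-3-methoxybenzyl]dihydrofuran-2(3H)-one
Product: 21 (3R,4R)-4-[4-(benzyloxy)-3-methoxybenzyl]-3-[4-({(1R,2R)-1-[4-(benzyloxy)-3-methoxyphenyl]-1,3-dihydroxypropan-2-yl}oxy)-3-methoxybenzyl]dihydrofuran-2(3H)-one
Conditions: NaBH4 (3 eq), THF/H2O 4:1, 0 °C, 2 h
Reagents that add atoms: none
Why: Reductive cleavage of the N-acyloxazolidinone to the primary alcohol, which at 0 °C is much faster than reduction of the γ-lactone and outruns retro-aldol, so both arm stereocentres are kept.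

Step 9
Reactants: 21 (3R,4R)-4-[4-(benzyloxy)-3-methoxybenzyl]-3-[4-({(1R,2R)-1-[4-(benzyloxy)-3-methoxyphenyl]-1,3-dihydroxypropan-2-yl}oxy)-3-methoxybenzyl]dihydrofuran-2(3H)-one
Product: 22 (3R,4R)-3-[4-({(1R,2R)-1,3-dihydroxy-1-(4-hydroxy-3-methoxyphenyl)propan-2-yl}oxy)-3-methoxybenzyl]-4-(4-hydroxy-3-methoxybenzyl)dihydrofuran-2(3H)-one (CNP0305334.1)
Conditions: H2 (1 atm), 10% Pd/C, EtOAc/EtOH, rt
Reagents that add atoms: none
Why: Hydrogenolysis of the two aryl benzyl ethers, which cleave far faster under neutral conditions than the secondary benzylic C–OH, the alkyl aryl ether or the lactone.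

## Compound list

1 | 3-(4-hydroxy-3-methoxyphenyl)propanoic acid | OC(=O)CCc1ccc(O)c(OC)c1 | starting material
2 | 3-[4-(benzyloxy)-3-methoxyphenyl]propanoic acid | OC(=O)CCc1ccc(OCc2ccccc2)c(OC)c1 | intermediate
3 | (S)-4-benzyloxazolidin-2-one | O=C1N[C@@H](Cc2ccccc2)CO1 | starting material
4 | mixed pivalic anhydride of 2 (not isolated) | CC(C)(C)C(=O)OC(=O)CCc1ccc(OCc2ccccc2)c(OC)c1 | intermediate
5 | (S)-4-benzyl-3-{3-[4-(benzyloxy)-3-methoxyphenyl]propanoyl}oxazolidin-2-one | O=C(CCc1ccc(OCc2ccccc2)c(OC)c1)N1[C@@H](Cc2ccccc2)COC1=O | intermediate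
6 | methyl 3-(4-hydroxy-3-methoxyphenyl)propanoate | COC(=O)CCc1ccc(O)c(OC)c1 | starting material
7 | methyl 3-[4-(tert-butyldimethylsilyloxy)-3-methoxyphenyl]propanoate | COC(=O)CCc1ccc(O[Si](C)(C)C(C)(C)C)c(OC)c1 | intermediate
8 | lithium (Z)-enolate of imide 5 (not isolated) | [Li]O/C(=C\Cc1ccc(OCc2ccccc2)c(OC)c1)N1[C@@H](Cc2ccccc2)COC1=O | intermediate
9 | lithium enolate of ester 7 (not isolated) | COC(O[Li])=CCc1ccc(O[Si](C)(C)C(C)(C)C)c(OC)c1 | intermediate
10 | methyl (3R)-3-[4-(benzyloxy)-3-methoxybenzyl]-4-[(S)-4-benzyl-2-oxooxazolidin-3-yl]-2-[4-(tert-butyldimethylsilyloxy)-3-methoxybenzyl]-4-oxobutanoate, C-2 epimer mixture | COC(=O)C(Cc1ccc(O[Si](C)(C)C(C)(C)C)c(OC)c1)[C@@H](Cc1ccc(OCc2ccccc2)c(OC)c1)C(=O)N1[C@@H](Cc2ccccc2)COC1=O | intermediate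
11 | methyl (3R)-3-[4-(benzyloxy)-3-methoxybenzyl]-2-[4-(tert-butyldimethylsilyloxy)-3-methoxybenzyl]-4-hydroxybutanoate, C-2 epimer mixture (not isolated) | COC(=O)C(Cc1ccc(O[Si](C)(C)C(C)(C)C)c(OC)c1)[C@@H](Cc1ccc(OCc2ccccc2)c(OC)c1)CO | intermediate
12 | (4R)-4-[4-(benzyloxy)-3-methoxybenzyl]-3-[4-(tert-butyldimethylsilyloxy)-3-methoxybenzyl]dihydrofuran-2(3H)-one, C-3 epimer mixture (not isolated) | COc1cc(C[C@H]2COC(=O)C2Cc2ccc(O[Si](C)(C)C(C)(C)C)c(OC)c2)ccc1OCc1ccccc1 | intermediate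
13 | (3R,4R)-4-[4-(benzyloxy)-3-methoxybenzyl]-3-[4-(tert-butyldimethylsilyloxy)-3-methoxybenzyl]dihydrofuran-2(3H)-one | COc1cc(C[C@H]2COC(=O)[C@@H]2Cc2ccc(O[Si](C)(C)C(C)(C)C)c(OC)c2)ccc1OCc1ccccc1 | intermediate
14 | (S)-4-benzyl-3-(2-chloroacetyl)oxazolidin-2-one | O=C(CCl)N1[C@@H](Cc2ccccc2)COC1=O | starting material
15 | caesium phenoxide from 13 (not isolated) | COc1cc(C[C@H]2COC(=O)[C@@H]2Cc2ccc([O-])c(OC)c2)ccc1OCc1ccccc1.[Cs+] | intermediate
16 | (3R,4R)-4-[4-(benzyloxy)-3-methoxybenzyl]-3-(4-{2-[(S)-4-benzyl-2-oxooxazolidin-3-yl]-2-oxoethoxy}-3-methoxybenzyl)dihydrofuran-2(3H)-one | COc1cc(C[C@H]2COC(=O)[C@@H]2Cc2ccc(OCC(=O)N3[C@@H](Cc4ccccc4)COC3=O)c(OC)c2)ccc1OCc1ccccc1 | intermediate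
17 | 4-(benzyloxy)-3-methoxybenzaldehyde | O=Cc1ccc(OCc2ccccc2)c(OC)c1 | starting material
18 | (Z)-dibutylboron enolate of 16 (not isolated) | COc1cc(C[C@H]2COC(=O)[C@@H]2Cc2ccc(O/C=C(\OB(CCCC)CCCC)N3[C@@H](Cc4ccccc4)COC3=O)c(OC)c2)ccc1OCc1ccccc1 | intermediate
19 | dibutylboron aldolate of 20 (not isolated) | COc1cc(C[C@H]2COC(=O)[C@@H]2Cc2ccc(O[C@H](C(=O)N3[C@@H](Cc4ccccc4)COC3=O)[C@H](OB(CCCC)CCCC)c3ccc(OCc4ccccc4)c(OC)c3)c(OC)c2)ccc1OCc1ccccc1 | intermediate
20 | (3R,4R)-4-[4-(benzyloxy)-3-methoxybenzyl]-3-[4-({(1R,2S)-1-[4-(benzyloxy)-3-methoxyphenyl]-3-[(S)-4-benzyl-2-oxooxazolidin-3-yl]-1-hydroxy-3-oxopropan-2-yl}oxy)-3-methoxybenzyl]dihydrofuran-2(3H)-one | COc1cc(C[C@H]2COC(=O)[C@@H]2Cc2ccc(O[C@H](C(=O)N3[C@@H](Cc4ccccc4)COC3=O)[C@H](O)c3ccc(OCc4ccccc4)c(OC)c3)c(OC)c2)ccc1OCc1ccccc1 | intermediate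
21 | (3R,4R)-4-[4-(benzyloxy)-3-methoxybenzyl]-3-[4-({(1R,2R)-1-[4-(benzyloxy)-3-methoxyphenyl]-1,3-dihydroxypropan-2-yl}oxy)-3-methoxybenzyl]dihydrofuran-2(3H)-one | COc1cc(C[C@H]2COC(=O)[C@@H]2Cc2ccc(O[C@H](CO)[C@H](O)c3ccc(OCc4ccccc4)c(OC)c3)c(OC)c2)ccc1OCc1ccccc1 | intermediate
22 | (3R,4R)-3-[4-({(1R,2R)-1,3-dihydroxy-1-(4-hydroxy-3-methoxyphenyl)propan-2-yl}oxy)-3-methoxybenzyl]-4-(4-hydroxy-3-methoxybenzyl)dihydrofuran-2(3H)-one | COc1cc(C[C@H]2COC(=O)[C@@H]2Cc2ccc(O[C@H](CO)[C@H](O)c3ccc(O)c(OC)c3)c(OC)c2)ccc1O | target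

## Step count and risks

Total steps: 9. Longest linear sequence: 8 (steps 1, 2, 4, 5, 6, 7, 8, 9, from dihydroferulic acid); step 3 is the only side branch.

Steps most likely to fail:

**Step 4 (oxidative hetero-coupling).** Homo-dimers of either enolate, low conversion and only moderate facial selectivity at the imide α-carbon are all possible. The fallback replaces the one-electron coupling by a two-electron SN2 reaction with a preformed enolonium equivalent. It sets out from 7: its lithium enolate 9 is hydroxylated with 2-(phenylsulfonyl)-3-phenyloxaziridine to give methyl 2-hydroxy-3-[4-(tert-butyldimethylsilyloxy)-3-methoxyphenyl]propanoate F1. This is converted (Tf2O, 2,6-lutidine, CH2Cl2, −78 °C) into methyl 3-[4-(tert-butyldimethylsilyloxy)-3-methoxyphenyl]-2-(trifluoromethylsulfonyloxy)propanoate F2. The lithium enolate 8 of imide 5 (LDA, THF, −78 → −20 °C) then displaces the triflate, with the auxiliary directing attack as in an Evans alkylation to give the same (R) centre. The fallback comes back to the route at 10 (again as a C-2 epimer mixture, corrected in step 5).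

**Step 6 (desilylative O-alkylation with the chloroacetyl imide).** The phenoxide or fluoride may attack the exocyclic imide carbonyl (acyl transfer) or exchange the chloride instead of giving the ether. The fallback builds the ether first and attaches the auxiliary afterwards. It sets out from 13: CsF and tert-butyl bromoacetate in DMF give tert-butyl 2-[4-({(3R,4R)-4-[4-(benzyloxy)-3-methoxybenzyl]-2-oxotetrahydrofuran-3-yl}methyl)-2-methoxyphenoxy]acetate F3. TFA in CH2Cl2 gives 2-[4-({(3R,4R)-4-[4-(benzyloxy)-3-methoxybenzyl]-2-oxotetrahydrofuran-3-yl}methyl)-2-methoxyphenoxy]acetic acid F4. PivCl/Et3N converts it into its mixed pivalic anhydride F5, which acylates oxazolidinone 3 (LiCl, THF). The fallback comes back at 16.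

**Step 8 (borohydride removal of the auxiliary).** The electron-rich β-hydroxy imide can undergo retro-aldol in the basic medium, and the lactone can be partly reduced. The fallback separates cleavage from reduction. It sets out from 20: LiOH/H2O2 in THF/H2O at 0 °C (then Na2SO3 and acidification to pH 2, which re-closes any opened lactone) gives (2S,3R)-3-[4-(benzyloxy)-3-methoxyphenyl]-2-[4-({(3R,4R)-4-[4-(benzyloxy)-3-methoxybenzyl]-2-oxotetrahydrofuran-3-yl}methyl)-2-methoxyphenoxy]-3-hydroxypropanoic acid F6. BH3·SMe2 in THF at 0 °C then reduces the free carboxylic acid selectively in the presence of the lactone. The fallback comes back at 21.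

## Further compounds

F1 | step 4 | methyl 2-hydroxy-3-[4-(tert-butyldimethylsilyloxy)-3-methoxyphenyl]propanoate (racemic) | COC(=O)C(O)Cc1ccc(O[Si](C)(C)C(C)(C)C)c(OC)c1
F2 | step 4 | methyl 3-[4-(tert-butyldimethylsilyloxy)-3-methoxyphenyl]-2-(trifluoromethylsulfonyloxy)propanoate (racemic) | COC(=O)C(OS(=O)(=O)C(F)(F)F)Cc1ccc(O[Si](C)(C)C(C)(C)C)c(OC)c1
F3 | step 6 | tert-butyl 2-[4-({(3R,4R)-4-[4-(benzyloxy)-3-methoxybenzyl]-2-oxotetrahydrofuran-3-yl}methyl)-2-methoxyphenoxy]acetate | COc1cc(C[C@H]2COC(=O)[C@@H]2Cc2ccc(OCC(=O)OC(C)(C)C)c(OC)c2)ccc1OCc1ccccc1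
F4 | step 6 | 2-[4-({(3R,4R)-4-[4-(benzyloxy)-3-methoxybenzyl]-2-oxotetrahydrofuran-3-yl}methyl)-2-methoxyphenoxy]acetic acid | COc1cc(C[C@H]2COC(=O)[C@@H]2Cc2ccc(OCC(=O)O)c(OC)c2)ccc1OCc1ccccc1
F5 | step 6 | mixed pivalic anhydride of F4 | COc1cc(C[C@H]2COC(=O)[C@@H]2Cc2ccc(OCC(=O)OC(=O)C(C)(C)C)c(OC)c2)ccc1OCc1ccccc1
F6 | step 8 | (2S,3R)-3-[4-(benzyloxy)-3-methoxyphenyl]-2-[4-({(3R,4R)-4-[4-(benzyloxy)-3-methoxybenzyl]-2-oxotetrahydrofuran-3-yl}methyl)-2-methoxyphenoxy]-3-hydroxypropanoic acid | COc1cc(C[C@H]2COC(=O)[C@@H]2Cc2ccc(O[C@H](C(=O)O)[C@H](O)c3ccc(OCc4ccccc4)c(OC)c3)c(OC)c2)ccc1OCc1ccccc1
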